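The seven-membered ring (C1 and C5–C10 in guaiane numbering) is made from the cyclohexane ring C5–C10 of an eudesmane-type cross-conjugated cyclohexadienone. Irradiation in acetic acid joins C1 to C5 and then breaks C5–C10, so that in one operation ring B takes up C1 and becomes seven-membered, ring A shrinks to the cyclopentenone, and C10, the future methyl-bearing alkene carbon, is acetoxylated. The step exploits the C1–C5 and C1–C10 bonds of the target, its C10 methyl and its C4 methyl, which directs the bond cleavage. The dienone comes from a silyloxycyclohexenone by cuprate addition and Robinson annulation; C5–H is set afterwards by reductive allylic transposition.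

Key step: step 5

Assumption: (S)-4-(tert-butyldimethylsilyloxy)cyclohex-2-en-1-one (1) is taken as a purchasable enantiopure building block.

Numbering remark: bicyclic compounds carry eudesmane numbering before step 5 (ring A = C1–C5, C10; ring B = C5–C10; C14 on C10, C15 on C4, isopropyl on C7) and guaiane numbering after it (five-membered ring C1–C5, seven-membered ring C1, C5–C10). The oxygen-bearing carbon of 1 becomes C8 and its carbonyl carbon becomes C5.

Step 1
Reactants: 1 (S)-4-(tert-butyldimethylsilyloxy)cyclohex-2-en-1-one
Product: 3 (4S,6RS)-4-(tert-butyldimethylsilyloxy)-6-methylcyclohex-2-en-1-one, via lithium dienolate 2 (not isolated)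
Conditions: LiN(i-Pr)2, THF, −78 °C; then MeI, −78 → −30 °C
Reagents that add atoms: iodomethane, CI
Why: Kinetic deprotonation of the enone at the α′ carbon gives the cross-conjugated lithium dienolate, which is C-methylated (enolate alkylation); the new methyl-bearing centre (later C10) forms as an epimer mixture that need not be controlled because it becomes quaternary in step 3 and sp2 in step 6.

Step 2
Reactants: 3 (4S,6RS)-4-(tert-butyldimethylsilyloxy)-6-methylcyclohex-2-en-1-one
Product: 5 (2RS,4S,5R)-4-(tert-butyldimethylsilyloxy)-2-methyl-5-(propan-2-yl)cyclohexan-1-one, via trimethylsilyl enol ether 4 (not isolated)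
Conditions: i-PrMgCl, CuBr·SMe2 (cat.), Me3SiCl, THF, −78 °C; then aq. citric acid, 0 °C
Reagents that add atoms: isopropylmagnesium chloride, CC(C)[Mg]Cl
Why: Copper-catalysed conjugate addition of the Grignard reagent, accelerated by Me3SiCl, should place the isopropyl group on the β carbon anti to the neighbouring silyloxy group, which sets C7 (R) trans to the C8 oxygen; mild acid then hydrolyses the silyl enol ether to the ketone.

Step 3
Reactants: 5 (2RS,4S,5R)-4-(tert-butyldimethylsilyloxy)-2-methyl-5-(propan-2-yl)cyclohexan-1-one; 6 pent-1-en-3-one (ethyl vinyl ketone)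
Product: 9 (7R,8S,10RS)-8-(tert-butyldimethylsilyloxy)eudesm-4-en-3-one, via Michael diketone 7 (not isolated), via aldol ketol 8 (not isolated)
Conditions: KOH, EtOH, −10 °C → rt; then 60 °C
Reagents that add atoms: none
Why: Robinson annulation: the more substituted, methyl-bearing enolate (the other α carbon is shielded by the isopropyl-bearing C7) adds to the vinyl ketone and intramolecular aldol condensation closes ring A with the C4 methyl in place; the quaternary C10 forms as two epimers, which converge in step 6.

Step 4
Reactants: 9 (7R,8S,10RS)-8-(tert-butyldimethylsilyloxy)eudesm-4-en-3-one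
Product: 10 (7R,8S,10RS)-8-(tert-butyldimethylsilyloxy)eudesma-1,4-dien-3-one
Conditions: DDQ, 1,4-dioxane, reflux
Reagents that add atoms: none
Why: DDQ dehydrogenation of a 4-en-3-one through its 2,4-dienol (hydride loss from C1) should give the cross-conjugated 1,4-dien-3-one; no stereocentre is touched.

Step 5
Reactants: 10 (7R,8S,10RS)-8-(tert-butyldimethylsilyloxy)eudesma-1,4-dien-3-one
Product: 12 (7R,8S)-8-(tert-butyldimethylsilyloxy)-3-oxoguai-4-en-10-yl acetate (C1 and C10 as formed), via cyclopropyl oxyallyl zwitterion 11 (not isolated)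
Conditions: hν (medium-pressure Hg lamp, Pyrex filter), AcOH, 15–20 °C, N2
Reagents that add atoms: acetic acid, CC(=O)O
Why: Excitation of the cross-conjugated dienone leads to bonding between the two β carbons C1 and C5 and to the bicyclo[3.1.0]hexenyl oxyallyl zwitterion 11; protonation on oxygen and cleavage of the cyclopropane bond C5–C10 with capture of acetate at C10 moves C5 from C10 to C1, so that ring A contracts to the cyclopentenone and ring B (C5–C10) grows to the seven-membered ring C1, C5–C10. The closest known reaction type is the photorearrangement of 4-methyl-substituted 6/6-fused cyclohexa-2,5-dienones (santonin type) to 5/7-fused 10-acyloxy or 10-hydroxy enones in acidic media. The three-membered ring closes by β,β′-bonding of the excited dienone (formally 3-exo) and is opened again in the same operation, which leaves the five-membered ring C1–C5 closed through the new C1–C5 bond and the seven-membered ring formed by one-carbon ring expansion. The new centres C1 and C10 follow from the C10 configuration of 10 (suprafacial C1–C5 bonding, acetate entering C10 anti to the breaking bond), but neither needs control because both become sp2 in step 6, and C7 and C8 are not touched. The step needs cleavage of C5–C10 instead of C1–C10 (which would give a spiro ketone) and trapping of the zwitterion before it shifts to a lumiketone: the C4 methyl group stabilises positive charge at C4 next to C5 and so directs the cleavage, and the acidic solvent supplies both proton and nucleophile.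

Step 6
Reactants: 12 (7R,8S)-8-(tert-butyldimethylsilyloxy)-3-oxoguai-4-en-10-yl acetate
Product: 13 (7R,8S)-8-(tert-butyldimethylsilyloxy)guaia-1(10),4-dien-3-one
Conditions: DBU, toluene, 40 °C
Reagents that add atoms: none
Why: Vinylogous E1cB elimination: DBU removes the γ proton at C1 and the dienolate expels acetate from C10, which should place the alkene at C1=C10 in conjugation with the enone and merge both diastereomer series; the silyloxy group is a much poorer leaving group and should stay.

Step 7
Reactants: 13 (7R,8S)-8-(tert-butyldimethylsilyloxy)guaia-1(10),4-dien-3-one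
Product: 14 (3R,7R,8S)-8-(tert-butyldimethylsilyloxy)guaia-1(10),4-dien-3-ol
Conditions: (S)-2-methyl-CBS-oxazaborolidine (cat.), BH3·SMe2, THF, −30 °C; then MeOH
Reagents that add atoms: none
Why: CBS reduction (1,2): the oxazaborolidine–borane complex binds the carbonyl with the methyl-substituted alkenyl arm as the large group and delivers hydride to one face, so the (3R) carbinol should be set by the catalyst, independent of the remote centres C7 and C8.

Step 8
Reactants: 14 (3R,7R,8S)-8-(tert-butyldimethylsilyloxy)guaia-1(10),4-dien-3-ol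
Product: 17 (5R,7R,8S)-8-(tert-butyldimethylsilyloxy)guaia-1(10),3-diene, via sulfonylhydrazide adduct 15 (not isolated), via allylic diazene 16 (not isolated)
Conditions: PPh3, diethyl azodicarboxylate, 2-nitrobenzenesulfonylhydrazide, THF, −30 °C → 23 °C
Reagents that add atoms: none
Why: Mitsunobu displacement of the allylic alcohol by the sulfonylhydrazide with inversion, loss of sulfinic acid to the monoalkyl diazene and retro-ene loss of N2 (reductive 1,3-transposition of an allylic alcohol); hydrogen passes from nitrogen to C5 on the face of the C3–N bond, that is anti to the original hydroxyl, which sets C5 (R) and moves the alkene to C3=C4 while C1=C10 stays.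

Step 9
Reactants: 17 (5R,7R,8S)-8-(tert-butyldimethylsilyloxy)guaia-1(10),3-diene
Product: 18 (5R,7R,8S)-guaia-1(10),3-dien-8-ol
Conditions: n-Bu4NF, THF, 0 °C → rt
Reagents that add atoms: none
Why: Fluoride cleaves the Si–O bond (driven by the Si–F bond) under conditions that leave the skipped diene and the doubly allylic C5–H alone; C8 keeps its configuration.

Step 10
Reactants: 18 (5R,7R,8S)-guaia-1(10),3-dien-8-ol; 19 4-acetoxy-3-methoxybenzoic acid
Product: 21 (5R,7R,8S)-guaia-1(10),3-dien-8-yl 4-acetoxy-3-methoxybenzoate, via O-acylisourea 20 (not isolated)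
Conditions: DCC, DMAP (cat.), CH2Cl2, 0 °C → rt
Reagents that add atoms: none
Why: Steglich esterification: DCC activates the acid as the O-acylisourea and DMAP passes the acyl group to the hindered secondary alcohol with retention at C8; the phenol is masked as its acetate so that it cannot be acylated.

Step 11
Reactants: 21 (5R,7R,8S)-guaia-1(10),3-dien-8-yl 4-acetoxy-3-methoxybenzoate
Product: 22 (5R,7R,8S)-guaia-1(10),3-dien-8-yl 4-hydroxy-3-methoxybenzoate (CNP0156298.2)
Conditions: K2CO3 (cat.), MeOH, 0 °C
Reagents that add atoms: none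
Why: Base-catalysed methanolysis (transesterification) should cleave the aryl acetate much faster than the hindered, electron-rich alkyl aroate and so release the phenol; no stereocentre is involved.

Compound list

1 | (S)-4-(tert-butyldimethylsilyloxy)cyclohex-2-en-1-one | CC(C)(C)[Si](C)(C)O[C@H]1CCC(=O)C=C1 | starting material
2 | lithium cross-conjugated dienolate of 1 (not isolated) | CC(C)(C)[Si](C)(C)O[C@H]1CC=C(O[Li])C=C1 | intermediate
3 | (4S,6RS)-4-(tert-butyldimethylsilyloxy)-6-methylcyclohex-2-en-1-one | CC(C)(C)[Si](C)(C)O[C@H]1CC(C)C(=O)C=C1 | intermediate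
4 | trimethylsilyl enol ether of 5, 4,5-trans (not isolated) | CC(C)(C)[Si](C)(C)O[C@H]1CC(C)C(O[Si](C)(C)C)=C[C@@H]1C(C)C | intermediate
5 | (2RS,4S,5R)-4-(tert-butyldimethylsilyloxy)-2-methyl-5-(propan-2-yl)cyclohexan-1-one | CC(C)(C)[Si](C)(C)O[C@H]1CC(C)C(=O)C[C@@H]1C(C)C | intermediate
6 | pent-1-en-3-one (ethyl vinyl ketone) | C=CC(=O)CC | starting material
7 | (4S,5R)-4-(tert-butyldimethylsilyloxy)-2-methyl-2-(3-oxopentyl)-5-(propan-2-yl)cyclohexan-1-one, C2 epimers (not isolated) | CC(C)(C)[Si](C)(C)O[C@H]1CC(C)(CCC(=O)CC)C(=O)C[C@@H]1C(C)C | intermediate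
8 | (7R,8S)-8-(tert-butyldimethylsilyloxy)-5-hydroxyeudesman-3-one, aldol ketol (not isolated) | CC(C)(C)[Si](C)(C)O[C@H]1CC2(C)CCC(=O)C(C)C2(O)C[C@@H]1C(C)C | intermediate
9 | (7R,8S,10RS)-8-(tert-butyldimethylsilyloxy)eudesm-4-en-3-one | CC(C)(C)[Si](C)(C)O[C@H]1CC2(C)CCC(=O)C(C)=C2C[C@@H]1C(C)C | intermediate
10 | (7R,8S,10RS)-8-(tert-butyldimethylsilyloxy)eudesma-1,4-dien-3-one | CC(C)(C)[Si](C)(C)O[C@H]1CC2(C)C=CC(=O)C(C)=C2C[C@@H]1C(C)C | intermediate
11 | cyclopropyl oxyallyl zwitterion, C1–C5 bonded, cyclopropane C1–C5–C10 (not isolated) | CC(C)(C)[Si](C)(C)O[C@H]1CC2(C)C3[CH+]C([O-])=C(C)C23C[C@@H]1C(C)C | intermediate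
12 | (7R,8S)-8-(tert-butyldimethylsilyloxy)-3-oxoguai-4-en-10-yl acetate, C1/C10 as formed | CC(C)(C)[Si](C)(C)O[C@H]1CC(C)(OC(C)=O)C2CC(=O)C(C)=C2C[C@@H]1C(C)C | intermediate
13 | (7R,8S)-8-(tert-butyldimethylsilyloxy)guaia-1(10),4-dien-3-one | CC(C)(C)[Si](C)(C)O[C@H]1CC(C)=C2CC(=O)C(C)=C2C[C@@H]1C(C)C | intermediate
14 | (3R,7R,8S)-8-(tert-butyldimethylsilyloxy)guaia-1(10),4-dien-3-ol | CC(C)(C)[Si](C)(C)O[C@H]1CC(C)=C2C[C@@H](O)C(C)=C2C[C@@H]1C(C)C | intermediate
15 | N-[(3S,7R,8S)-8-(tert-butyldimethylsilyloxy)guaia-1(10),4-dien-3-yl]-2-nitrobenzenesulfonohydrazide (not isolated) | CC(C)(C)[Si](C)(C)O[C@H]1CC(C)=C2C[C@H](N(N)S(=O)(=O)c3ccccc3[N+](=O)[O-])C(C)=C2C[C@@H]1C(C)C | intermediate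
16 | (3S,7R,8S)-8-(tert-butyldimethylsilyloxy)guaia-1(10),4-dien-3-yldiazene (not isolated) | CC(C)(C)[Si](C)(C)O[C@H]1CC(C)=C2C[C@H](N=N)C(C)=C2C[C@@H]1C(C)C | intermediate
17 | (5R,7R,8S)-8-(tert-butyldimethylsilyloxy)guaia-1(10),3-diene | CC(C)(C)[Si](C)(C)O[C@H]1CC(C)=C2CC=C(C)[C@H]2C[C@@H]1C(C)C | intermediate
18 | (5R,7R,8S)-guaia-1(10),3-dien-8-ol | O[C@H]1CC(C)=C2CC=C(C)[C@H]2C[C@@H]1C(C)C | intermediate
19 | 4-acetoxy-3-methoxybenzoic acid | CC(=O)Oc1ccc(C(=O)O)cc1OC | starting material
20 | O-(4-acetoxy-3-methoxybenzoyl)-N,N'-dicyclohexylisourea (not isolated) | CC(=O)Oc1ccc(C(=O)OC(=NC2CCCCC2)NC2CCCCC2)cc1OC | intermediate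
21 | (5R,7R,8S)-guaia-1(10),3-dien-8-yl 4-acetoxy-3-methoxybenzoate | CC(=O)Oc1ccc(C(=O)O[C@H]2CC(C)=C3CC=C(C)[C@H]3C[C@@H]2C(C)C)cc1OC | intermediate
22 | (5R,7R,8S)-guaia-1(10),3-dien-8-yl 4-hydroxy-3-methoxybenzoate (CNP0156298.2) | COc1cc(C(=O)O[C@H]2CC(C)=C3CC=C(C)[C@H]3C[C@@H]2C(C)C)ccc1O | target

Total step count: 11. Longest linear sequence: 11 steps (1 → 22; 6 and 19 are bought).

Steps most likely to fail

Step 5. The acidic medium may strip the silyl ether during the irradiation, and if acetate traps the zwitterion too slowly the material may drain into lumiketone or spiro ketone, or the enone product may be photolysed further. The fallback sets out from 10 and separates deprotection, ring expansion and alkene formation, with water as the trap and a dehydration in place of the acetate elimination. n-Bu4NF removes the silyl group to give (7R,8S,10RS)-8-hydroxyeudesma-1,4-dien-3-one F1. Irradiation of F1 in refluxing 45% aqueous acetic acid should give (7R,8S)-8,10-dihydroxyguai-4-en-3-one F2. TBSCl and imidazole silylate only the secondary alcohol to give (7R,8S)-8-(tert-butyldimethylsilyloxy)-10-hydroxyguai-4-en-3-one F3. Dehydration of the tertiary alcohol with the Burgess reagent, followed by DBU to draw the alkene isomers into conjugation, returns to the route at 13.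

Step 8. The activated dienylic alcohol may ionise to a cation delocalised over C3, C5 and C10, which would erode the inversion at C3 (and with it the C5 configuration), allow attack at the wrong terminus or end in elimination to a fulvene. The fallback sets out from 14 and replaces the diazene retro-ene by a palladium hydride transfer. Formylation (acetic formic anhydride, pyridine) gives (3R,7R,8S)-8-(tert-butyldimethylsilyloxy)guaia-1(10),4-dien-3-yl formate F4. With Pd(OAc)2 and n-Bu3P in THF, zerovalent palladium formed in the flask should ionise the formate with inversion, and the palladium hydride left after loss of carbon dioxide should deliver hydrogen to the more substituted terminus C5 from the metal face, anti to the original oxygen. This is the same stereochemical result as in step 8 and returns to the route at 17.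

Step 3. Under hydroxide the Michael addition may take place at the wrong α carbon, the vinyl ketone may polymerise, or the adduct may revert. The fallback sets out from 5 and uses a regiodefined enol derivative and Lewis acid instead of equilibrating enolates. Me3SiCl, NaI and Et3N in MeCN should give the more substituted (thermodynamic) trimethylsilyl enol ether, (4S,5R)-4-(tert-butyldimethylsilyloxy)-2-methyl-5-(propan-2-yl)-1-(trimethylsilyloxy)cyclohex-1-ene F5. Mukaiyama–Michael addition of F5 to 6 (BF3·OEt2, CH2Cl2, −78 °C) gives diketone 7, now isolated, and KOH in MeOH closes it by aldol condensation, returning to the route at 9.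

Further compounds

F1 | step 5 | (7R,8S,10RS)-8-hydroxyeudesma-1,4-dien-3-one | O[C@H]1CC2(C)C=CC(=O)C(C)=C2C[C@@H]1C(C)C
F2 | step 5 | (7R,8S)-8,10-dihydroxyguai-4-en-3-one, C1/C10 as formed | O[C@H]1CC(C)(O)C2CC(=O)C(C)=C2C[C@@H]1C(C)C
F3 | step 5 | (7R,8S)-8-(tert-butyldimethylsilyloxy)-10-hydroxyguai-4-en-3-one, C1/C10 as formed | CC(C)(C)[Si](C)(C)O[C@H]1CC(C)(O)C2CC(=O)C(C)=C2C[C@@H]1C(C)C
F4 | step 8 | (3R,7R,8S)-8-(tert-butyldimethylsilyloxy)guaia-1(10),4-dien-3-yl formate | CC(C)(C)[Si](C)(C)O[C@H]1CC(C)=C2C[C@@H](OC=O)C(C)=C2C[C@@H]1C(C)C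
F5 | step 3 | (4S,5R)-4-(tert-butyldimethylsilyloxy)-2-methyl-5-(propan-2-yl)-1-(trimethylsilyloxy)cyclohex-1-ene | CC(C)(C)[Si](C)(C)O[C@H]1CC(C)=C(O[Si](C)(C)C)C[C@@H]1C(C)C
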